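Ring A numbering used throughout: C1 carries the 2‑arylethyl chain, C2 and C6 the benzyl groups, C3 and C5 oxygen, C4 hydrogen; C7 is the benzylic carbon on C2.

## Structural features

The target, C28H26O5, is a polyphenol built on one pentasubstituted benzene (ring A) that carries three 4‑hydroxyphenyl rings through saturated links only: a CH2CH2 chain at C1 and one CH2 each at C2 and C6. Ring A is a resorcinol with hydroxyls at C3 and C5, and its only unsubstituted position, C4, lies between the two oxygens. A mirror plane runs through C1 and C4 and there is no stereocentre, so the whole problem is one of substitution pattern. The fragile elements are the five free phenols (an electron‑rich, air‑sensitive resorcinol) and the two 4‑hydroxybenzyl groups at C2 and C6, which sit ortho and para to the ring A oxygens and can be lost or moved by ipso‑protonation under strong acid. The real difficulty is regiochemical: three contiguous carbon substituents (C6, C1, C2) must be placed on a resorcinol while its most nucleophilic position, C4, stays free, which rules out stepwise Friedel–Crafts benzylation of a preformed resorcinol. The key step uses the fact that C3–C4–C5–C6, with oxygen on C3 and C5 and a benzyl carbon on C6, is the diene of a 4‑benzyl‑1‑methoxy‑3‑silyloxycyclohexa‑1,3‑diene. C1–C2, carrying the arylethyl chain and C7, is an alkyne once C7 is written as a ketone, so a (4+2)/retro‑(4+2) sequence delivers ring A with all six substituents placed.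

## Logic of the disconnections

15 to 14. The four O–CH3 bonds are cut last. Methyl ethers keep every phenol inert to strong amide base, to 160 °C and to protic acid, and all fall in one Lewis‑acid operation. The gain is that every earlier compound is non‑acidic and stable to oxidation. The demand on the forward step is complete ether cleavage without protonating ring A at the benzyl‑bearing carbons.

14 to 12 (through 13). The C7 methylene is written as a carbonyl. This deliberately breaks the symmetry of the target: one benzyl arm becomes an aroyl group, and this carbonyl is the group that polarizes the C1–C2 unit for ring construction. Nothing extraneous is introduced, because the carbonyl carbon is a skeletal atom of the target. The forward step must deoxygenate a diaryl ketone flanked by two ortho substituents without touching the other benzylic positions.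

12 to 6 and 9 (through 11 and 10). After the two‑carbon bridge across C3 and C6 is mentally restored, the ring bonds C1–C6 and C2–C3 are cut. This splits the molecule into two fragments of similar size and makes the route convergent; ring A and its full substitution pattern arise in one operation. The forward step demands one regiochemical sense (C6 to C1, C3 to C2), enough reactivity to join a fully substituted diene terminus to a disubstituted alkyne, and a temperature at which the bridge is expelled.

9 to 7 and 8. The bond between the alkyne carbon and the carbonyl carbon is cut, which leads to two catalogue compounds in one step. The forward step must stop at mono‑acylation. A stoichiometric metalated alkyne can add a second time to the ynone, so catalytic palladium/copper coupling is chosen instead.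

6 to 4 (through 5). The O–Si bond is cut. The forward step must enolize toward C6 (cross‑conjugated dienolate) and not toward C4, and must deliver a hydrolytically labile diene that is used without chromatography.

4 to 1 and 2 (through 3). The bond between C6 and its benzyl carbon is cut. This is the α′‑alkylation of a vinylogous ester and reduces the diene to two cheap materials. The forward step demands kinetic enolate formation, C‑ rather than O‑alkylation, and mono‑alkylation.

## Other disconnections considered

Alternative 1: The cut is C1–C6 alone, opening ring A to the open‑chain cinnamoyl triketone A1, which already holds every carbon of the target. In the forward direction base would make the C6 methylene add to the C1 ketone; dehydration and enolization would give the stilbene resorcinol A2, and one catalytic hydrogenation would saturate the alkene and remove the three benzyl ethers to give 15.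
- In its favour: the closure is biomimetic and needs no heat, and the position of every substituent is fixed by the constitution of the chain. The endgame is a single neutral hydrogenation, which is better than the two acidic steps after the key step of the chosen plan.
- Against it: A1 is hard to assemble, since a 1,3,5‑tricarbonyl chain with one α‑benzyl branch and an enone terminus needs polyanion acylations of uncertain site selectivity. A1 also has several competing closures: oxa‑Michael addition of an enol oxygen to the cinnamoyl β‑carbon, dehydrative closure to a 4‑pyranone, and enolization at C2 and C4, which are far more acidic than the C6 position that must react. The electrophile is a conjugated carbonyl next to a branched carbon.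
- Comparison: on structure both plans place all six substituents, but the chosen plan joins two separately purified fragments while A1 is linear. On mechanism the aldol route has several nucleophile–electrophile pairings to control, whereas the cycloaddition has one regiochemical question answered by two cooperating donor groups. On step economy the alternative is better after the key step (one step against two), but the four or five steps expected for A1 make the totals equal at best.

Alternative 2: The cut is C3–C4 in a non‑aromatic ring. The δ‑keto ester A3 would cyclize under alkoxide base, its methyl ketone enolate attacking the ester carbon, to give the cyclohexane‑1,3‑dione A4. Dehydrogenation would give the resorcinol A5, and ether cleavage as in step 6 would give 15.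
- In its favour: the chemistry is classical, cheap enolate chemistry with no sealed‑tube thermolysis, so the ring closure itself is the more scalable one, which is a point better than the chosen plan. Regiochemical certainty is equal, since the acyclic chain fixes each substituent.
- Against it: three stereocentres are created in A3 and A4 only to be destroyed, so diastereomer mixtures burden purification and analysis. Building A3 needs a conjugate addition to an α,β‑disubstituted enone, which is slow and reversible. The late aromatization of a 4,5,6‑trisubstituted dione is an oxidation in the presence of three electron‑rich 4‑methoxyphenyl‑substituted benzylic positions that are themselves prone to oxidation.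
- Comparison: on mechanism the chosen plan reaches the aromatic oxidation level automatically by loss of the bridge, whereas here it needs a separate and uncertain oxidation. On step economy about three steps to A3, then cyclization, aromatization and deprotection give six to seven steps, equal to or longer than the chosen six.

Alternative 3: The cuts are C2–C3 and C4–C5. Heating the cyclobutenone A6 with ethoxyacetylene A7 would open A6 to a vinylketene, which adds A7 by (2+2); four‑electron ring opening and six‑electron electrocyclization then give the phenol A8. One Lewis‑acid ether cleavage (ethyl and methyl ethers together) would give 15.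
- In its favour: the regiochemistry is dictated by the mechanism, which equals the chosen plan. All three carbon arms arrive at the CH2 oxidation level, so no ketone has to be reduced, and only one step follows the key step, which is better than the chosen plan. The temperature needed is also lower.
- Against it: the burden moves to A6, a 2,3,4‑trisubstituted cyclobutenone. A ketene–alkyne (2+2) route to A6 would need an unsymmetrical dialkyl alkyne with no electronic bias (regioisomers) and an alkylketene prone to dimerization; the other route is a multistep 4‑alkylation of a simpler cyclobutenone. The vinylketene must also open with its benzyl group turned outward for the electrocyclization to proceed.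
- Comparison: on structure both are convergent two‑component benzannulations. Here the small partner A7 supplies only C3 and C4, so nearly the whole skeleton rests on A6, whereas 6 and 9 are each one or two steps from catalogue compounds with unambiguous regiochemistry. On step economy the alternative would be equal or one step shorter only if A6 were available in three steps, which is doubtful.

Key step: step 4

Assumption: 7 is taken as a catalogue compound; the aryloxyboron species present in step 6 before hydrolysis and the organometallic species of the catalytic cycle of step 3 are not single defined compounds and are not numbered.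

Step 1
Reactants: 1 3‑methoxycyclohex‑2‑en‑1‑one; 2 4‑methoxybenzyl bromide
Product: 4 3‑methoxy‑6‑(4‑methoxybenzyl)cyclohex‑2‑en‑1‑one (racemic), via lithium dienolate 3 (not isolated)
Conditions: LiN(iPr)2 (1.1 equiv), THF, –78 °C; then 2 (1.05 equiv), –78 °C → rt
Reagents that add atoms: none
Why: Stork–Danheiser α′‑alkylation: the amide base removes the C6 proton of the vinylogous ester kinetically to give the cross‑conjugated dienolate 3, which the reactive benzylic bromide alkylates on carbon; the new C6 stereocentre forms racemic and is erased in step 2.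

Step 2
Reactants: 4 3‑methoxy‑6‑(4‑methoxybenzyl)cyclohex‑2‑en‑1‑one
Product: 6 1‑methoxy‑4‑(4‑methoxybenzyl)‑3‑(trimethylsilyloxy)cyclohexa‑1,3‑diene, via lithium dienolate 5 (not isolated)
Conditions: LiN(iPr)2 (1.2 equiv), THF, –78 °C; Me3SiCl (1.5 equiv), –78 °C → rt; pentane, filtration under Ar, concentration; used crude
Reagents that add atoms: chlorotrimethylsilane, C[Si](C)(C)Cl
Why: A second kinetic deprotonation again takes the α′ proton at C6 rather than the γ proton at C4, and the hard silicon electrophile traps dienolate 5 on oxygen; this enolate O‑silylation is the standard entry to 1‑alkoxy‑3‑silyloxy dienes, and it removes the stereocentre of 4.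

Step 3
Reactants: 7 4‑(4‑methoxyphenyl)but‑1‑yne; 8 4‑methoxybenzoyl chloride
Product: 9 1,5‑bis(4‑methoxyphenyl)pent‑2‑yn‑1‑one
Conditions: PdCl2(PPh3)2 (2 mol %), CuI (4 mol %), Et3N (1.5 equiv), THF, rt, Ar
Reagents that add atoms: none
Why: Acyl Sonogashira coupling: the aroyl chloride adds oxidatively to zerovalent palladium, the copper acetylide formed from 7 with CuI and Et3N transmetallates, and reductive elimination gives the ynone; no strongly nucleophilic acetylide is present, so a second addition to the ketone is avoided.

Step 4
Reactants: 6 1‑methoxy‑4‑(4‑methoxybenzyl)‑3‑(trimethylsilyloxy)cyclohexa‑1,3‑diene; 9 1,5‑bis(4‑methoxyphenyl)pent‑2‑yn‑1‑one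
Product: 12 {4‑hydroxy‑6‑methoxy‑3‑(4‑methoxybenzyl)‑2‑[2‑(4‑methoxyphenyl)ethyl]phenyl}(4‑methoxyphenyl)methanone, via bicyclo[2.2.2]octadiene adduct 10 (not isolated), via aryl trimethylsilyl ether 11 (not isolated)
Conditions: 6 (1.5 equiv), xylenes, sealed tube, 160 °C; then 1 M HCl, THF, rt
Reagents that add atoms: none
Why: Thermal Diels–Alder reaction of the electron‑rich diene 6 with the electron‑poor ynone 9 should give the bicyclo[2.2.2]octa‑2,5‑diene 10 in a concerted but asynchronous process in which the C1–C6 bond leads. On continued heating 10 undergoes retro‑(4+2) cleavage of its saturated two‑carbon bridge, expelling ethene and leaving the aromatic silyl ether 11; gain of aromaticity and loss of a gas make this irreversible. The closest known reaction type is the Alder–Rickert synthesis of resorcinol derivatives from 1‑alkoxy‑3‑silyloxycyclohexa‑1,3‑dienes and acetylenic ketones, esters or aldehydes. Ring A is closed by intermolecular (4+2) cycloaddition, both ring bonds (C1–C6 and C2–C3) forming suprafacially on diene and alkyne in one step, and is then aromatized by cycloreversion. The only stereocentres formed are the two bridgeheads of 10, which are tied to each other by the bicycle, arise racemic and vanish with the loss of ethene, so no stereocontrol is needed. The selectivity required is regiochemical: the C3 methoxy and C5 silyloxy groups both raise the HOMO coefficient at the benzyl‑bearing terminus C6, and the carbonyl places the larger LUMO coefficient on the alkyne β‑carbon, so C6 joins C1 and the aroyl group ends on C2 next to the methoxy group. Dilute acid in the work‑up removes the silyl group of 11 to give 12 and returns excess 6 to 4.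

Step 5
Reactants: 12 {4‑hydroxy‑6‑methoxy‑3‑(4‑methoxybenzyl)‑2‑[2‑(4‑methoxyphenyl)ethyl]phenyl}(4‑methoxyphenyl)methanone
Product: 14 5‑methoxy‑2,4‑bis(4‑methoxybenzyl)‑3‑[2‑(4‑methoxyphenyl)ethyl]phenol, via diarylmethanol 13 (not isolated)
Conditions: Et3SiH (4 equiv), CF3CO2H/CH2Cl2 1:1, 0 °C → rt
Reagents that add atoms: none
Why: Ionic hydrogenation: the protonated ketone accepts hydride from the silane to give 13, which ionizes to a diarylmethyl cation stabilized by the para hydroxyl and ortho methoxy groups of ring A and by the 4‑methoxyphenyl ring and takes a second hydride; aryl ethers, the phenol and the other benzylic CH2 groups are inert, and the racemic centre of 13 disappears.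

Step 6
Reactants: 14 5‑methoxy‑2,4‑bis(4‑methoxybenzyl)‑3‑[2‑(4‑methoxyphenyl)ethyl]phenol
Product: 15 4,6‑bis(4‑hydroxybenzyl)‑5‑[2‑(4‑hydroxyphenyl)ethyl]benzene‑1,3‑diol (target)
Conditions: BBr3 (8 equiv), CH2Cl2, –78 °C → rt; then H2O, 0 °C
Reagents that add atoms: none
Why: Lewis‑acid cleavage of aryl methyl ethers: boron coordinates each ether oxygen, bromide attacks the methyl group in an SN2 step and hydrolysis frees the phenols; the hydrocarbon skeleton offers no other reactive site, and starting cold limits protonation of ring A.

Compound list

1 | 3‑methoxycyclohex‑2‑en‑1‑one | COC1=CC(=O)CCC1 | starting material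
2 | 4‑methoxybenzyl bromide | COc1ccc(CBr)cc1 | starting material
3 | lithium 5‑methoxycyclohexa‑1,5‑dien‑1‑olate | [Li+].[O-]C1=CCCC(OC)=C1 | intermediate
4 | 3‑methoxy‑6‑(4‑methoxybenzyl)cyclohex‑2‑en‑1‑one (racemic) | COC1=CC(=O)C(Cc2ccc(OC)cc2)CC1 | intermediate
5 | lithium 5‑methoxy‑2‑(4‑methoxybenzyl)cyclohexa‑1,5‑dien‑1‑olate | [Li+].[O-]C1=C(Cc2ccc(OC)cc2)CCC(OC)=C1 | intermediate
6 | 1‑methoxy‑4‑(4‑methoxybenzyl)‑3‑(trimethylsilyloxy)cyclohexa‑1,3‑diene | COC1=CC(O[Si](C)(C)C)=C(Cc2ccc(OC)cc2)CC1 | intermediate
7 | 4‑(4‑methoxyphenyl)but‑1‑yne | C#CCCc1ccc(OC)cc1 | starting material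
8 | 4‑methoxybenzoyl chloride | COc1ccc(C(=O)Cl)cc1 | starting material
9 | 1,5‑bis(4‑methoxyphenyl)pent‑2‑yn‑1‑one | COc1ccc(CCC#CC(=O)c2ccc(OC)cc2)cc1 | intermediate
10 | (4‑methoxyphenyl){1‑methoxy‑4‑(4‑methoxybenzyl)‑3‑[2‑(4‑methoxyphenyl)ethyl]‑5‑(trimethylsilyloxy)bicyclo[2.2.2]octa‑2,5‑dien‑2‑yl}methanone (racemic) | COC12CCC(Cc3ccc(OC)cc3)(C(O[Si](C)(C)C)=C1)C(CCc1ccc(OC)cc1)=C2C(=O)c1ccc(OC)cc1 | intermediate
11 | {6‑methoxy‑3‑(4‑methoxybenzyl)‑2‑[2‑(4‑methoxyphenyl)ethyl]‑4‑(trimethylsilyloxy)phenyl}(4‑methoxyphenyl)methanone | COc1cc(O[Si](C)(C)C)c(Cc2ccc(OC)cc2)c(CCc2ccc(OC)cc2)c1C(=O)c1ccc(OC)cc1 | intermediate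
12 | {4‑hydroxy‑6‑methoxy‑3‑(4‑methoxybenzyl)‑2‑[2‑(4‑methoxyphenyl)ethyl]phenyl}(4‑methoxyphenyl)methanone | COc1cc(O)c(Cc2ccc(OC)cc2)c(CCc2ccc(OC)cc2)c1C(=O)c1ccc(OC)cc1 | intermediate
13 | 4‑[hydroxy(4‑methoxyphenyl)methyl]‑5‑methoxy‑2‑(4‑methoxybenzyl)‑3‑[2‑(4‑methoxyphenyl)ethyl]phenol (racemic) | COc1cc(O)c(Cc2ccc(OC)cc2)c(CCc2ccc(OC)cc2)c1C(O)c1ccc(OC)cc1 | intermediate
14 | 5‑methoxy‑2,4‑bis(4‑methoxybenzyl)‑3‑[2‑(4‑methoxyphenyl)ethyl]phenol | COc1cc(O)c(Cc2ccc(OC)cc2)c(CCc2ccc(OC)cc2)c1Cc1ccc(OC)cc1 | intermediate
15 | 4,6‑bis(4‑hydroxybenzyl)‑5‑[2‑(4‑hydroxyphenyl)ethyl]benzene‑1,3‑diol | Oc1ccc(CCc2c(Cc3ccc(O)cc3)c(O)cc(O)c2Cc2ccc(O)cc2)cc1 | target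

Total step count: 6. Longest linear sequence: 5 steps (steps 1, 2, 4, 5 and 6, counted from 1); the branch to 9 is one step (step 3).

Steps least certain to work

Step 4 (key step). The most likely failure is slow bond formation between the fully substituted diene terminus C6 and the substituted alkyne carbon C1. That would let thermal 1,5‑hydrogen shifts in the diene, desilylation and oligomerization of the ynone compete before cycloaddition occurs. The fallback sets out from 7, uses 6 unchanged and comes back at 13. Lithiation of 7 (n‑BuLi, THF, –78 °C) and formylation with DMF should give 5‑(4‑methoxyphenyl)pent‑2‑ynal F1, a smaller and more electrophilic dienophile with the same polarization. Heated with 6 it should give the bicyclic adduct 1‑methoxy‑4‑(4‑methoxybenzyl)‑3‑[2‑(4‑methoxyphenyl)ethyl]‑5‑(trimethylsilyloxy)bicyclo[2.2.2]octa‑2,5‑diene‑2‑carbaldehyde F2, which should lose ethene to 6‑methoxy‑3‑(4‑methoxybenzyl)‑2‑[2‑(4‑methoxyphenyl)ethyl]‑4‑(trimethylsilyloxy)benzaldehyde F3. Acidic work‑up should give 4‑hydroxy‑6‑methoxy‑3‑(4‑methoxybenzyl)‑2‑[2‑(4‑methoxyphenyl)ethyl]benzaldehyde F4. Addition of 4‑MeOC6H4MgBr (3 equiv, the first consumed by the phenol; THF, 0 °C → rt) should give 13, which is taken on with Et3SiH and CF3CO2H as in step 5 to 14.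

Step 2. The trimethylsilyl dienol ether may hydrolyse during isolation, and some deprotonation toward C4 would put a regioisomeric diene into the key step unnoticed, because the crude material is not purified. The fallback sets out from 4 and comes back at 12. Deprotonation as in step 2 and trapping with tBuMe2SiOTf should give 3‑(tert‑butyldimethylsilyloxy)‑1‑methoxy‑4‑(4‑methoxybenzyl)cyclohexa‑1,3‑diene F5, robust enough to be chromatographed on base‑washed silica and checked for regiochemistry. Heated with 9 it should pass through (4‑methoxyphenyl){5‑(tert‑butyldimethylsilyloxy)‑1‑methoxy‑4‑(4‑methoxybenzyl)‑3‑[2‑(4‑methoxyphenyl)ethyl]bicyclo[2.2.2]octa‑2,5‑dien‑2‑yl}methanone F6 to {4‑(tert‑butyldimethylsilyloxy)‑6‑methoxy‑3‑(4‑methoxybenzyl)‑2‑[2‑(4‑methoxyphenyl)ethyl]phenyl}(4‑methoxyphenyl)methanone F7, which Bu4NF in THF should cleave to 12.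

Step 5. Hydride delivery to the hindered, strongly stabilized diarylmethyl cation may be slow. The cation could then alkylate an arene instead (seven‑membered ring closure onto the arylethyl ring, or intermolecular attack at C4 of ring A), or the acid could strip the benzyl group from C6. The fallback sets out from 12 and comes back at 14, avoiding acid altogether. With NaBH4 in hot aqueous NaOH the ketone should be reduced to 13, whose para‑phenoxide expels hydroxide to give the quinone methide 5‑methoxy‑2‑(4‑methoxybenzyl)‑4‑(4‑methoxybenzylidene)‑3‑[2‑(4‑methoxyphenyl)ethyl]cyclohexa‑2,5‑dien‑1‑one F8. Conjugate hydride addition to F8 should give 14; this is the known reduction of para‑hydroxyaryl ketones to alkylphenols.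

Step 6. Hydrogen bromide formed during the reaction may protonate ring A at C2 or C6 and cause loss or migration of a benzyl group, and the flanked ring A methyl ether may cleave incompletely. The fallback sets out from 14 and comes back at 15. Nucleophilic demethylation with NaSEt in DMF at 140 °C removes the methyl groups by SN2 attack of thiolate under basic conditions, in which ipso‑protonation cannot occur; no new compound lies on this path.

## Further compounds

F1 | step 4 | 5‑(4‑methoxyphenyl)pent‑2‑ynal | COc1ccc(CCC#CC=O)cc1
F2 | step 4 | 1‑methoxy‑4‑(4‑methoxybenzyl)‑3‑[2‑(4‑methoxyphenyl)ethyl]‑5‑(trimethylsilyloxy)bicyclo[2.2.2]octa‑2,5‑diene‑2‑carbaldehyde (racemic) | COC12CCC(Cc3ccc(OC)cc3)(C(O[Si](C)(C)C)=C1)C(CCc1ccc(OC)cc1)=C2C=O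
F3 | step 4 | 6‑methoxy‑3‑(4‑methoxybenzyl)‑2‑[2‑(4‑methoxyphenyl)ethyl]‑4‑(trimethylsilyloxy)benzaldehyde | COc1cc(O[Si](C)(C)C)c(Cc2ccc(OC)cc2)c(CCc2ccc(OC)cc2)c1C=O
F4 | step 4 | 4‑hydroxy‑6‑methoxy‑3‑(4‑methoxybenzyl)‑2‑[2‑(4‑methoxyphenyl)ethyl]benzaldehyde | COc1cc(O)c(Cc2ccc(OC)cc2)c(CCc2ccc(OC)cc2)c1C=O
F5 | step 2 | 3‑(tert‑butyldimethylsilyloxy)‑1‑methoxy‑4‑(4‑methoxybenzyl)cyclohexa‑1,3‑diene | COC1=CC(O[Si](C)(C)C(C)(C)C)=C(Cc2ccc(OC)cc2)CC1
F6 | step 2 | (4‑methoxyphenyl){5‑(tert‑butyldimethylsilyloxy)‑1‑methoxy‑4‑(4‑methoxybenzyl)‑3‑[2‑(4‑methoxyphenyl)ethyl]bicyclo[2.2.2]octa‑2,5‑dien‑2‑yl}methanone (racemic) | COC12CCC(Cc3ccc(OC)cc3)(C(O[Si](C)(C)C(C)(C)C)=C1)C(CCc1ccc(OC)cc1)=C2C(=O)c1ccc(OC)cc1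
F7 | step 2 | {4‑(tert‑butyldimethylsilyloxy)‑6‑methoxy‑3‑(4‑methoxybenzyl)‑2‑[2‑(4‑methoxyphenyl)ethyl]phenyl}(4‑methoxyphenyl)methanone | COc1cc(O[Si](C)(C)C(C)(C)C)c(Cc2ccc(OC)cc2)c(CCc2ccc(OC)cc2)c1C(=O)c1ccc(OC)cc1
F8 | step 5 | 5‑methoxy‑2‑(4‑methoxybenzyl)‑4‑(4‑methoxybenzylidene)‑3‑[2‑(4‑methoxyphenyl)ethyl]cyclohexa‑2,5‑dien‑1‑one (alkene geometry not defined) | COC1=CC(=O)C(Cc2ccc(OC)cc2)=C(CCc2ccc(OC)cc2)C1=Cc1ccc(OC)cc1
F0 | step 6 | none | none
A1 | alternative 1 | (E)‑4‑[4‑(benzyloxy)benzyl]‑1,9‑bis[4‑(benzyloxy)phenyl]non‑1‑ene‑3,5,7‑trione (racemic) | O=C(/C=C/c1ccc(OCc2ccccc2)cc1)C(Cc1ccc(OCc2ccccc2)cc1)C(=O)CC(=O)CCc1ccc(OCc2ccccc2)cc1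
A2 | alternative 1 | 4,6‑bis[4‑(benzyloxy)benzyl]‑5‑{(E)‑2‑[4‑(benzyloxy)phenyl]ethenyl}benzene‑1,3‑diol | Oc1cc(O)c(Cc2ccc(OCc3ccccc3)cc2)c(/C=C/c2ccc(OCc3ccccc3)cc2)c1Cc1ccc(OCc2ccccc2)cc1
A3 | alternative 2 | methyl 2,4‑bis(4‑methoxybenzyl)‑3‑[2‑(4‑methoxyphenyl)ethyl]‑5‑oxohexanoate (diastereomer mixture) | COC(=O)C(Cc1ccc(OC)cc1)C(CCc1ccc(OC)cc1)C(Cc1ccc(OC)cc1)C(C)=O
A4 | alternative 2 | 4,6‑bis(4‑methoxybenzyl)‑5‑[2‑(4‑methoxyphenyl)ethyl]cyclohexane‑1,3‑dione (diastereomer mixture) | COc1ccc(CCC2C(Cc3ccc(OC)cc3)C(=O)CC(=O)C2Cc2ccc(OC)cc2)cc1
A5 | alternative 2 | 4,6‑bis(4‑methoxybenzyl)‑5‑[2‑(4‑methoxyphenyl)ethyl]benzene‑1,3‑diol | COc1ccc(CCc2c(Cc3ccc(OC)cc3)c(O)cc(O)c2Cc2ccc(OC)cc2)cc1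
A6 | alternative 3 | 2,4‑bis(4‑methoxybenzyl)‑3‑[2‑(4‑methoxyphenyl)ethyl]cyclobut‑2‑en‑1‑one (racemic) | O=C1C(Cc2ccc(OC)cc2)=C(CCc2ccc(OC)cc2)C1Cc1ccc(OC)cc1
A7 | alternative 3 | ethoxyacetylene (ethoxyethyne) | CCOC#C
A8 | alternative 3 | 5‑ethoxy‑2,4‑bis(4‑methoxybenzyl)‑3‑[2‑(4‑methoxyphenyl)ethyl]phenol | CCOc1cc(O)c(Cc2ccc(OC)cc2)c(CCc2ccc(OC)cc2)c1Cc1ccc(OC)cc1
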